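**Plan**
1. Numbering: bridgeheads C1 and C5; ring A = C1–C2(aryl A, 3-hydroxy-4,5-dimethoxyphenyl)–O3–C4–C5; ring B = C5–C6(aryl B, 3,4,5-trimethoxyphenyl)–O7–C8–C1.
2. The retrosynthesis cuts the two benzylic C–O bonds O3–C2 and O7–C6 first, giving a 1,4-diaryl-2,3-bis(hydroxymethyl)butane-1,4-diol, and then C1–C2 (aldol) and C5–C6 (conjugate addition of an aryl acyl-anion equivalent).
3. Enabling feature: C5 and C1 are adjacent and are the β- and α-carbons of a butenolide whose carbonyl is C8 and whose γ-carbon C4 is at the acetal level, so C4 can carry a removable chiral alkoxy group while C5–C6 and C1–C2 are made on the ring.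
4. Forward: the C6–C5–C1–C2 chain is joined in one flask on the menthyloxybutenolide; dithiane hydrolysis and hydride reduction turn C8 and C4 into CH2OH; ring B and ring A close last, each by C–O bond formation at a benzylic cation.
5. Stereochemistry: the acetal centre (crystallised (5R)-epimer from (−)-menthol) directs C5 (anti), C5 directs C1 (trans), and C1/C5 direct C2 and C6 (aryl groups exo) in the final closure.

Key step: step 5

**Remarks on the chemistry**
- Absolute sense: addition anti to the acetal substituent gives the (1R,5R) bridgeheads only from the (5R)-butenolide, i.e. the acetal of natural (−)-menthol. The (5S)-acetal of (+)-menthol would lead to the enantiomeric series.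
- The carbinol centres C2 (from the aldol) and C6 (from ketone reduction) are transient. They are expected to form as epimer mixtures, are carried forward unseparated and are both ionised in step 8. Structures are drawn for one epimer: C2 as the anti-aldol (R) centre, C6 as S.
- Locants C1–C8 below refer to the target numbering.

**Route**

Step 1
Reactants: 1 furfural
Product: 3 5-hydroxyfuran-2(5H)-one (racemic), via furfural endoperoxide 2 (not isolated)
Conditions: O2, visible light, rose bengal (cat.), MeOH, 20 °C
Reagents that add atoms: oxygen, O=O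
Why: Dye-sensitised singlet-oxygen [4+2] cycloaddition to the furan gives endoperoxide 2, which methanol cleaves with loss of the formyl carbon as methyl formate (furan photooxygenation), leaving the hydroxybutenolide.

Step 2
Reactants: 3 5-hydroxyfuran-2(5H)-one; 4 (−)-menthol
Product: 5 (5R)-5-[(1R,2S,5R)-menthyloxy]furan-2(5H)-one
Conditions: CSA (cat.), toluene, reflux with azeotropic removal of water; crystallisation from petroleum ether; mother liquor re-equilibrated with CSA and recrystallised
Reagents that add atoms: none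
Why: Acid-catalysed acetalisation of the cyclic hemiacetal gives both C5 epimers, which interconvert through the oxocarbenium ion, so the acetal stereocentre is set by selective crystallisation of the (5R)-epimer with recycling of the mother liquor.

Step 3
Reactants: 6 3,4,5-trimethoxybenzaldehyde
Product: 7 2-(3,4,5-trimethoxyphenyl)-1,3-dithiane
Conditions: HS(CH2)3SH, BF3·OEt2 (cat.), CH2Cl2, 0 °C to rt
Reagents that add atoms: propane-1,3-dithiol, SCCCS
Why: Lewis-acid-catalysed dithioacetalisation of an aromatic aldehyde is general and leaves the aryl methyl ethers untouched.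

Step 4
Reactants: 8 3-hydroxy-4,5-dimethoxybenzaldehyde
Product: 9 3-benzyloxy-4,5-dimethoxybenzaldehyde
Conditions: BnBr, K2CO3, DMF, rt
Reagents that add atoms: benzyl bromide, BrCc1ccccc1
Why: Williamson ether synthesis on the phenoxide installs a benzyl ether that tolerates organolithium, mercury-assisted hydrolysis, hydride and dilute acid and is removed last by hydrogenolysis.

Step 5
Reactants: 7 2-(3,4,5-trimethoxyphenyl)-1,3-dithiane; 5 (5R)-5-[(1R,2S,5R)-menthyloxy]furan-2(5H)-one; 9 3-benzyloxy-4,5-dimethoxybenzaldehyde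
Product: 12 (3S,4R,5R)-3-[(R)-(3-benzyloxy-4,5-dimethoxyphenyl)(hydroxy)methyl]-5-[(1R,2S,5R)-menthyloxy]-4-[2-(3,4,5-trimethoxyphenyl)-1,3-dithian-2-yl]dihydrofuran-2(3H)-one (trans,trans lactone; anti-aldol epimer drawn), via lithiated dithiane 10 (not isolated), via lithium enolate 11 (not isolated)
Conditions: n-BuLi, THF, −78 to −30 °C; 5, −78 °C; 9, −78 °C; sat. aq. NH4Cl, −78 °C
Reagents that add atoms: none
Why: n-BuLi deprotonates C2 of the dithiane (Corey–Seebach umpolung) to the soft, sulfur- and aryl-stabilised anion 10, which adds 1,4 to the butenolide at C5 to form C5–C6 and the ring-locked lithium enolate 11, and 11 then adds to aldehyde 9 through a closed, lithium-bridged chair transition state to form C1–C2. The closest known reaction type is the tandem conjugate addition–aldol of 2-lithio-2-aryl-1,3-dithianes to 5-alkoxyfuran-2(5H)-ones with aromatic aldehydes as the enolate trap. No ring is closed in this step. C5 is controlled by the acetal centre, because the anion enters the planar enoate on the face opposite the menthyloxy group; C1 is controlled by C5, because the aldehyde approaches the enolate opposite the very large dithianyl substituent, which gives the trans,trans lactone; the carbinol centre C2 is only weakly biased towards the anti-aldol epimer by the chair transition state of the E-enolate and needs no control. The step needs 1,4- over 1,2-addition and an aldol that outruns proton transfer and retro-aldol; the delocalised dithiane anion, the unhindered β-carbon of the electron-poor butenolide, the low temperature and the cold NH4Cl quench should secure these.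

Step 6
Reactants: 12 trans,trans dithianyl hydroxy lactone
Product: 13 (3S,4R,5R)-3-[(R)-(3-benzyloxy-4,5-dimethoxyphenyl)(hydroxy)methyl]-5-[(1R,2S,5R)-menthyloxy]-4-(3,4,5-trimethoxybenzoyl)dihydrofuran-2(3H)-one
Conditions: HgO, BF3·OEt2 (promoter), THF–H2O (85:15), rt
Reagents that add atoms: water, O
Why: Hydrolysis of the S,S-acetal assisted by thiophilic divalent mercury (thionium ion captured by water) should unmask the aryl ketone under mildly acidic conditions that leave the mixed acetal, the β-hydroxy lactone and the benzyl ether intact, and no stereocentre is formed or epimerised because the trans lactone is the stable arrangement.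

Step 7
Reactants: 13 keto hydroxy lactone
Product: 14 (1R,2R,3R,4S)-1-(3-benzyloxy-4,5-dimethoxyphenyl)-2,3-bis(hydroxymethyl)-4-(3,4,5-trimethoxyphenyl)butane-1,4-diol (carbinol epimers at butane C1 and C4 carried together)
Conditions: LiAlH4 (excess), THF, −20 °C to reflux; H2O, aq. NaOH
Reagents that add atoms: none
Why: Hydride reduction with LiAlH4 converts the aryl ketone into the C6 carbinol (new centre, uncontrolled and not needed), the lactone carbonyl into the C8 primary alcohol and, because opening of the 5-alkoxy lactone exposes C4 as an aldehyde, the acetal carbon into the C4 primary alcohol with release of menthol, as is standard for 5-alkoxybutyrolactones.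

Step 8
Reactants: 14 tetraol
Product: 16 (1R,2S,5R,6S)-2-(3-benzyloxy-4,5-dimethoxyphenyl)-6-(3,4,5-trimethoxyphenyl)-3,7-dioxabicyclo[3.3.0]octane, via monocyclic tetrahydrofuran diol 15 (not isolated)
Conditions: CSA (0.1 equiv), CH2Cl2, 4 Å MS, 0 °C to rt; Et3N quench
Reagents that add atoms: none
Why: Acid-catalysed SN1 cyclodehydration, a known route from 1,4-diaryl-2,3-bis(hydroxymethyl)butane-1,4-diols to furofurans, ionises each benzylic carbinol to an alkoxyaryl-stabilised cation that is captured in a 5-exo sense by the 1,4-related primary hydroxyl (C8–OH at C6, C4–OH at C2), and allylic 1,3-strain in the cation keeps the aryl group anti to the neighbouring ring carbon, so C2 and C6 should both emerge S with the aryl groups exo from either carbinol epimer (15 is drawn with ring B closed first; the order is immaterial).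

Step 9
Reactants: 16 benzyl-protected furofuran
Product: 17 (1R,2S,5R,6S)-2-(3-hydroxy-4,5-dimethoxyphenyl)-6-(3,4,5-trimethoxyphenyl)-3,7-dioxabicyclo[3.3.0]octane (target)
Conditions: H2 (1 atm), 10% Pd/C, EtOAc, rt, stopped at one equivalent of H2
Reagents that add atoms: none
Why: Heterogeneous hydrogenolysis of an aryl benzyl ether over palladium in a neutral solvent is much faster than cleavage of the ring benzylic C–O bonds of the furofuran, so the phenol should be released with all four stereocentres untouched.

**Compound list**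
1 | furfural | O=Cc1ccco1 | starting material
2 | 2,3,7-trioxabicyclo[2.2.1]hept-5-ene-1-carbaldehyde (furfural endoperoxide, racemic) | O=CC12OOC(O1)C=C2 | intermediate
3 | 5-hydroxyfuran-2(5H)-one (racemic) | O=C1C=CC(O)O1 | intermediate
4 | (−)-menthol, (1R,2S,5R)-2-isopropyl-5-methylcyclohexanol | CC(C)[C@@H]1CC[C@@H](C)C[C@H]1O | starting material
5 | (5R)-5-[(1R,2S,5R)-menthyloxy]furan-2(5H)-one | O=C1C=C[C@H](O[C@@H]2C[C@H](C)CC[C@H]2C(C)C)O1 | intermediate
6 | 3,4,5-trimethoxybenzaldehyde | COc1cc(C=O)cc(OC)c1OC | starting material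
7 | 2-(3,4,5-trimethoxyphenyl)-1,3-dithiane | COc1cc(C2SCCCS2)cc(OC)c1OC | intermediate
8 | 3-hydroxy-4,5-dimethoxybenzaldehyde | COc1cc(C=O)cc(O)c1OC | starting material
9 | 3-benzyloxy-4,5-dimethoxybenzaldehyde | COc1cc(C=O)cc(OCc2ccccc2)c1OC | intermediate
10 | 2-lithio-2-(3,4,5-trimethoxyphenyl)-1,3-dithiane | [Li]C1(c2cc(OC)c(OC)c(OC)c2)SCCCS1 | intermediate
11 | lithium (4R,5R)-5-[(1R,2S,5R)-menthyloxy]-4-[2-(3,4,5-trimethoxyphenyl)-1,3-dithian-2-yl]-4,5-dihydrofuran-2-olate | [Li]OC1=C[C@@H](C2(c3cc(OC)c(OC)c(OC)c3)SCCCS2)[C@H](O[C@@H]2C[C@H](C)CC[C@H]2C(C)C)O1 | intermediate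
12 | (3S,4R,5R)-3-[(R)-(3-benzyloxy-4,5-dimethoxyphenyl)(hydroxy)methyl]-5-[(1R,2S,5R)-menthyloxy]-4-[2-(3,4,5-trimethoxyphenyl)-1,3-dithian-2-yl]dihydrofuran-2(3H)-one | O=C1O[C@@H](O[C@@H]2C[C@H](C)CC[C@H]2C(C)C)[C@H](C2(c3cc(OC)c(OC)c(OC)c3)SCCCS2)[C@H]1[C@@H](O)c1cc(OC)c(OC)c(OCc2ccccc2)c1 | intermediate
13 | (3S,4R,5R)-3-[(R)-(3-benzyloxy-4,5-dimethoxyphenyl)(hydroxy)methyl]-5-[(1R,2S,5R)-menthyloxy]-4-(3,4,5-trimethoxybenzoyl)dihydrofuran-2(3H)-one | O=C1O[C@@H](O[C@@H]2C[C@H](C)CC[C@H]2C(C)C)[C@H](C(=O)c2cc(OC)c(OC)c(OC)c2)[C@H]1[C@@H](O)c1cc(OC)c(OC)c(OCc2ccccc2)c1 | intermediate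
14 | (1R,2R,3R,4S)-1-(3-benzyloxy-4,5-dimethoxyphenyl)-2,3-bis(hydroxymethyl)-4-(3,4,5-trimethoxyphenyl)butane-1,4-diol | OC[C@H]([C@H](O)c1cc(OC)c(OC)c(OC)c1)[C@H](CO)[C@@H](O)c1cc(OC)c(OC)c(OCc2ccccc2)c1 | intermediate
15 | [(2S,3R,4R)-4-[(R)-(3-benzyloxy-4,5-dimethoxyphenyl)(hydroxy)methyl]-2-(3,4,5-trimethoxyphenyl)tetrahydrofuran-3-yl]methanol | OC[C@@H]1[C@@H](c2cc(OC)c(OC)c(OC)c2)OC[C@@H]1[C@@H](O)c1cc(OC)c(OC)c(OCc2ccccc2)c1 | intermediate
16 | (1R,2S,5R,6S)-2-(3-benzyloxy-4,5-dimethoxyphenyl)-6-(3,4,5-trimethoxyphenyl)-3,7-dioxabicyclo[3.3.0]octane | COc1cc([C@H]2OC[C@H]3[C@@H]2CO[C@@H]3c2cc(OC)c(OC)c(OC)c2)cc(OCc2ccccc2)c1OC | intermediate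
17 | (1R,2S,5R,6S)-2-(3-hydroxy-4,5-dimethoxyphenyl)-6-(3,4,5-trimethoxyphenyl)-3,7-dioxabicyclo[3.3.0]octane | COc1cc([C@H]2OC[C@H]3[C@@H]2CO[C@@H]3c2cc(OC)c(OC)c(OC)c2)cc(O)c1OC | target

**Count**
Total steps: 9. Longest linear sequence: 7 steps (steps 1, 2, 5, 6, 7, 8, 9, from furfural).

**Steps most likely to fail**

Step 8. The cations may close with poor exo/endo discrimination, the product may re-ionise and epimerise under the acid, or a long-lived cation may alkylate the neighbouring electron-rich ring. The fallback sets out from 14 and returns at 16. It gives up the single kinetic pass in favour of an equilibrate, separate and recycle sequence: the closure is run to completion with acid, 16 is separated by chromatography or crystallisation from its endo-aryl epimers, drawn for the C2 epimer (1R,2R,5R,6S)-2-(3-benzyloxy-4,5-dimethoxyphenyl)-6-(3,4,5-trimethoxyphenyl)-3,7-dioxabicyclo[3.3.0]octane F1, and F1 is re-exposed to acid (dilute HCl in EtOH, warm) so that it re-opens through the same benzylic cation and re-closes to a mixture that again contains 16; the cycle is repeated. Acid epimerisation of furofuran benzylic ethers is known chemistry.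

Step 5. The enolate may be lost to proton transfer, the hindered enolate may add sluggishly, or the aldolate may revert before the quench. The fallback sets out from 5 and 7 and returns at 12. The two bond formations are decoupled: the conjugate addition is quenched with NH4Cl and the Michael adduct (4R,5R)-5-[(1R,2S,5R)-menthyloxy]-4-[2-(3,4,5-trimethoxyphenyl)-1,3-dithian-2-yl]dihydrofuran-2(3H)-one F2 is isolated and purified. F2 is then re-enolised with LiN(iPr)2 in THF at −78 °C, transmetallated with ZnCl2 to a less basic zinc enolate that is less prone to retro-aldol, and treated with 9 to give 12 with the same trans relationship at C1.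

Step 6. Retro-aldol cleavage, ionisation of the benzylic carbinol or loss of the acetal may compete with unmasking of the hindered dithiane on the lactone. The fallback sets out from 12 and returns at 14 by changing the order of events. LiAlH4 in THF first reduces the lactone and acetal of 12 to the robust triol (1R,2R,3R)-1-(3-benzyloxy-4,5-dimethoxyphenyl)-2-(hydroxymethyl)-3-[2-(3,4,5-trimethoxyphenyl)-1,3-dithian-2-yl]butane-1,4-diol F3. Alkylative hydrolysis of the dithiane (MeI, CaCO3, MeCN–H2O, 40 °C) then gives the keto triol (2R,3R,4R)-4-(3-benzyloxy-4,5-dimethoxyphenyl)-4-hydroxy-2,3-bis(hydroxymethyl)-1-(3,4,5-trimethoxyphenyl)butan-1-one F4, expected to rest as its cyclic hemiketal. NaBH4 in MeOH at 0 °C reduces F4 to tetraol 14.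

**Further compounds**
F1 | step 8 | (1R,2R,5R,6S)-2-(3-benzyloxy-4,5-dimethoxyphenyl)-6-(3,4,5-trimethoxyphenyl)-3,7-dioxabicyclo[3.3.0]octane | COc1cc([C@@H]2OC[C@H]3[C@@H]2CO[C@@H]3c2cc(OC)c(OC)c(OC)c2)cc(OCc2ccccc2)c1OC
F2 | step 5 | (4R,5R)-5-[(1R,2S,5R)-menthyloxy]-4-[2-(3,4,5-trimethoxyphenyl)-1,3-dithian-2-yl]dihydrofuran-2(3H)-one | O=C1C[C@@H](C2(c3cc(OC)c(OC)c(OC)c3)SCCCS2)[C@H](O[C@@H]2C[C@H](C)CC[C@H]2C(C)C)O1
F3 | step 6 | (1R,2R,3R)-1-(3-benzyloxy-4,5-dimethoxyphenyl)-2-(hydroxymethyl)-3-[2-(3,4,5-trimethoxyphenyl)-1,3-dithian-2-yl]butane-1,4-diol | OC[C@H](C1(c2cc(OC)c(OC)c(OC)c2)SCCCS1)[C@H](CO)[C@@H](O)c1cc(OC)c(OC)c(OCc2ccccc2)c1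
F4 | step 6 | (2R,3R,4R)-4-(3-benzyloxy-4,5-dimethoxyphenyl)-4-hydroxy-2,3-bis(hydroxymethyl)-1-(3,4,5-trimethoxyphenyl)butan-1-one | OC[C@H](C(=O)c1cc(OC)c(OC)c(OC)c1)[C@H](CO)[C@@H](O)c1cc(OC)c(OC)c(OCc2ccccc2)c1
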